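## Retrosynthetic overview

1. Labdane numbering is used (ring A = C1–C5 + C10, ring B = C5–C10, side chain C11–C16). The target is the glycerol 1-acetate 3-ester of (5R,10R,13R)-labd-8-en-15-oic acid 16, and the ester and acetate are made last from 16, (S)-solketal and vinyl acetate.
2. Enabling feature: ring B is a cyclohexene whose only double bond, C8=C9, lies between C7 and the quaternary C10, and the gem-dimethyl carbon C4 of ring A is bonded to C5. Ring B is therefore a Diels–Alder retron (diene C7=C8–C9=C10, dienophile C5=C6), and C4 written as a ketone activates that dienophile from inside ring A.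
3. Key disconnection: C5–C10 and C6–C7, leading to the acyclic (Z)-trienone 12. One intramolecular Diels–Alder reaction closes ring B (the cycloadduct) and ring A (tether C1–C4), ring A being completed by the C5–C10 bond. C5 is then epimerised and C4=O converted into CMe2.
4. Trienone 12 comes from acetylacetone (C8, C9, C10 and both methyls), iodide 3 from methyl hydrogen (R)-3-methylglutarate (C11–C16, carries C13), hexa-1,5-dien-3-ol (C1–C6) and CH2Br2 (C7). A (Z)-enol triflate and a B-alkyl Suzuki coupling fix the C9=C10 geometry.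
5. Ring order: no carbocycle before step 8; rings B and A in step 8, with the C5–C10 bond that completes ring A as the last ring-forming bond; no ring is closed afterwards.

Key step: step 8

Assumption (chemistry): the (S)-oxazaborolidinium catalyst of step 8 is taken to present the Si face of C5 of the bound enone to the diene (α-C–H···O binding model for enones); if the opposite sense is found, the (R)-catalyst is used with no other change. The carbinol centre of 8–11 is racemic and is destroyed in step 7.

## Route

Step 1
Reactants: 1 (3R)-5-methoxy-3-methyl-5-oxopentanoic acid (methyl hydrogen (R)-3-methylglutarate)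
Product: 2 methyl (3R)-5-hydroxy-3-methylpentanoate
Conditions: BH3·SMe2, THF, 0 °C to rt; then H2O
Reagents that add atoms: none
Why: Borane reduces the free carboxylic acid much faster than the methyl ester (chemoselective borane reduction), the stereocentre is not touched, and crude 2 is carried on at once to avoid lactonisation.

Step 2
Reactants: 2 methyl (3R)-5-hydroxy-3-methylpentanoate
Product: 3 methyl (3S)-5-iodo-3-methylpentanoate
Conditions: I2, PPh3, imidazole, CH2Cl2, 0 °C to rt
Reagents that add atoms: iodine, II
Why: Appel-type iodination of the primary alcohol; the descriptor changes from R to S only because iodine changes the CIP priorities.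

Step 3
Reactants: 3 methyl (3S)-5-iodo-3-methylpentanoate; 4 pentane-2,4-dione (acetylacetone, excess)
Product: 5 methyl (3R)-6-acetyl-3-methyl-7-oxooctanoate
Conditions: K2CO3, acetone, reflux
Reagents that add atoms: none
Why: C-alkylation of the acetylacetone enolate by an unhindered primary iodide (1,3-diketone alkylation); the excess of 4 suppresses dialkylation and the diketone is symmetrical.

Step 4
Reactants: 5 methyl (3R)-6-acetyl-3-methyl-7-oxooctanoate
Product: 7 methyl (3R,6Z)-6-acetyl-3-methyl-7-{[(trifluoromethyl)sulfonyl]oxy}oct-6-enoate, via sodium enolate 6 (not isolated)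
Conditions: NaH, Et2O, 0 °C; then Tf2O, −78 to 0 °C
Reagents that add atoms: trifluoromethanesulfonic anhydride, O=S(=O)(OS(=O)(=O)C(F)(F)F)C(F)(F)F
Why: The sodium enolate of the 1,3-diketone is a U-shaped chelate with both oxygens cis, so O-triflation should place the triflate cis to the remaining acetyl group ((Z)-enol triflate formation from a β-dicarbonyl compound); only the diketone is acidic enough to be deprotonated.

Step 5
Reactants: 8 hexa-1,5-dien-3-ol (racemic); 7 methyl (3R,6Z)-6-acetyl-3-methyl-7-{[(trifluoromethyl)sulfonyl]oxy}oct-6-enoate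
Product: 10 methyl (3R,6Z)-6-acetyl-11-hydroxy-3,7-dimethyltrideca-6,12-dienoate (both C11 epimers), via alkylborane 9 (not isolated)
Conditions: 9-BBN (2.2 equiv), THF, 0 °C to rt; then 7, PdCl2(dppf), AsPh3, K3PO4 (3 M aq.), DMF, rt
Reagents that add atoms: none
Why: 9-BBN hydroborates the unhindered allyl-type vinyl group in preference to the vinyl group on the O-borylated carbinol carbon, and the B-alkyl Suzuki–Miyaura coupling of the vinylogous acyl triflate goes with retention, so C1 ends cis to the acetyl group (the future C8).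

Step 6
Reactants: 10 methyl (3R,6Z)-6-acetyl-11-hydroxy-3,7-dimethyltrideca-6,12-dienoate
Product: 11 methyl (3R,6Z)-11-hydroxy-3,7-dimethyl-6-(prop-1-en-2-yl)trideca-6,12-dienoate (both C11 epimers)
Conditions: Zn, CH2Br2, TiCl4, THF/CH2Cl2, 0 °C to rt
Reagents that add atoms: dibromomethane, BrCBr
Why: The non-basic Takai–Lombardo methylenation converts the hindered, enolisable conjugated ketone into the isopropenyl group (C7=C8) and tolerates the ester and the free hydroxyl; without base, no dienolate can scramble the C9=C10 geometry.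

Step 7
Reactants: 11 methyl (3R,6Z)-11-hydroxy-3,7-dimethyl-6-(prop-1-en-2-yl)trideca-6,12-dienoate
Product: 12 methyl (3R,6Z)-3,7-dimethyl-11-oxo-6-(prop-1-en-2-yl)trideca-6,12-dienoate
Conditions: Dess–Martin periodinane, CH2Cl2, 0 °C; cold filtration through silica, used at once
Reagents that add atoms: none
Why: Dess–Martin oxidation of the secondary allylic alcohol gives the vinyl ketone under neutral conditions and removes the racemic carbinol centre; 12 is kept cold so that no uncatalysed cyclisation occurs before step 8.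

Step 8
Reactants: 12 methyl (3R,6Z)-3,7-dimethyl-11-oxo-6-(prop-1-en-2-yl)trideca-6,12-dienoate
Product: 13 methyl (3R)-5-[(4aR,8aR)-2,8a-dimethyl-5-oxo-3,4,4a,5,6,7,8,8a-octahydronaphthalen-1-yl]-3-methylpentanoate (cis-fused)
Conditions: (S)-3,3-diphenyl-1-(o-tolyl)tetrahydro-1H,3H-pyrrolo[1,2-c][1,3,2]oxazaborole·Tf2NH (20 mol %), CH2Cl2, −78 to −40 °C
Reagents that add atoms: none
Why: The cationic boron Lewis acid binds the C4 ketone and lowers the LUMO of the C5=C6 vinyl ketone, and a concerted but asynchronous intramolecular [4+2] cycloaddition follows in which the unhindered C6–C7 bond leads and the C5–C10 bond closes at the tertiary allylic diene terminus, so the polarity of the enone matches the hindered diene. The closest known reaction types are the Lewis acid-promoted intramolecular Diels–Alder reaction of 1,7,9-decatrien-3-ones to 1-octalones and the oxazaborolidinium-catalysed enantioselective Diels–Alder reaction of vinyl ketones, including transannular cases with the ketone inside the connecting chain. Ring B is closed as the cycloadduct cyclohexene (bonds C6–C7 and C5–C10, with the new double bond at C8=C9 where the target has it), and ring A is closed by the same C5–C10 bond across the tether C1–C4 in the fused (type 1) mode. The quaternary centre C10 is set by the diene face that the catalyst-bound enone reaches, that is by the chiral Lewis acid (Si face of C5); C5 is set relative to C10 by the (Z)-geometry of C9=C10, because a tether on the inner diene position can reach C5 only through the carbonyl-exo transition state, which gives the cis-fused octalone alone. The selectivities needed are diene-face selectivity, secured by the catalyst, and a single ring-fusion mode, secured by the Z-diene, whose C8 methyl group also disfavours the s-trans rotamer by allylic strain. The low temperature keeps the uncatalysed cyclisation and the [1,5]-hydrogen shift of the Z-diene from competing, and C13 is too remote to influence or be influenced.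

Step 9
Reactants: 13 methyl (3R)-5-[(4aR,8aR)-2,8a-dimethyl-5-oxo-3,4,4a,5,6,7,8,8a-octahydronaphthalen-1-yl]-3-methylpentanoate
Product: 14 methyl (3R)-5-[(4aS,8aR)-2,8a-dimethyl-5-oxo-3,4,4a,5,6,7,8,8a-octahydronaphthalen-1-yl]-3-methylpentanoate (trans-fused)
Conditions: NaOMe (0.2 equiv), MeOH, rt
Reagents that add atoms: none
Why: Reversible enolisation at C5, α to the C4 ketone, should equilibrate the kinetic cis adduct to the trans-fused 1-decalone (thermodynamic epimerisation, by analogy with 4-oxo-5α-steroids; also the result of axial protonation anti to the angular methyl); C10 and C13 cannot epimerise, NaOMe in MeOH leaves the methyl ester unchanged, and any remaining cis isomer is separated and resubmitted.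

Step 10
Reactants: 14 methyl (3R)-5-[(4aS,8aR)-2,8a-dimethyl-5-oxo-3,4,4a,5,6,7,8,8a-octahydronaphthalen-1-yl]-3-methylpentanoate
Product: 15 methyl (3R)-3-methyl-5-[(4aR,8aR)-2,5,5,8a-tetramethyl-3,4,4a,5,6,7,8,8a-octahydronaphthalen-1-yl]pentanoate
Conditions: Me2Zn, TiCl4 (Me2TiCl2 formed in the flask), CH2Cl2, −30 °C to rt
Reagents that add atoms: dimethylzinc, C[Zn]C
Why: Reetz geminal dimethylation: Me2TiCl2 adds methyl to the ketone, the tertiary titanium alkoxide ionises and the C4 cation takes the second methyl group, while esters and unactivated alkenes are tolerated; C4 is not stereogenic, and the C5 descriptor returns to R only through the priority change.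

Step 11
Reactants: 15 methyl (3R)-3-methyl-5-[(4aR,8aR)-2,5,5,8a-tetramethyl-3,4,4a,5,6,7,8,8a-octahydronaphthalen-1-yl]pentanoate
Product: 16 (3R)-3-methyl-5-[(4aR,8aR)-2,5,5,8a-tetramethyl-3,4,4a,5,6,7,8,8a-octahydronaphthalen-1-yl]pentanoic acid
Conditions: LiOH, THF/MeOH/H2O, 40 °C; then 1 M HCl
Reagents that add atoms: lithium hydroxide, [Li+].[OH-]
Why: Saponification of an unhindered methyl ester; C13 is β to the carboxyl group and cannot epimerise.

Step 12
Reactants: 16 (3R)-3-methyl-5-[(4aR,8aR)-2,5,5,8a-tetramethyl-3,4,4a,5,6,7,8,8a-octahydronaphthalen-1-yl]pentanoic acid; 17 [(4S)-2,2-dimethyl-1,3-dioxolan-4-yl]methanol ((S)-solketal)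
Product: 18 [(4R)-2,2-dimethyl-1,3-dioxolan-4-yl]methyl (3R)-3-methyl-5-[(4aR,8aR)-2,5,5,8a-tetramethyl-3,4,4a,5,6,7,8,8a-octahydronaphthalen-1-yl]pentanoate
Conditions: EDC·HCl, DMAP, CH2Cl2, 0 °C to rt
Reagents that add atoms: none
Why: Steglich-type esterification of the primary alcohol of the acetonide; no bond to the glycerol stereocentre is made or broken, and its descriptor changes from S to R only through the CIP priorities.

Step 13
Reactants: 18 [(4R)-2,2-dimethyl-1,3-dioxolan-4-yl]methyl (3R)-3-methyl-5-[(4aR,8aR)-2,5,5,8a-tetramethyl-3,4,4a,5,6,7,8,8a-octahydronaphthalen-1-yl]pentanoate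
Product: 19 (2R)-2,3-dihydroxypropyl (3R)-3-methyl-5-[(4aR,8aR)-2,5,5,8a-tetramethyl-3,4,4a,5,6,7,8,8a-octahydronaphthalen-1-yl]pentanoate
Conditions: AcOH/H2O (4:1), 40 °C
Reagents that add atoms: none
Why: Mild acid hydrolysis of the isopropylidene acetal frees the 1,2-diol; the ester and the already most-substituted C8=C9 alkene are stable, and weak acid keeps acyl migration to O-2 slow.

Step 14
Reactants: 19 (2R)-2,3-dihydroxypropyl (3R)-3-methyl-5-[(4aR,8aR)-2,5,5,8a-tetramethyl-3,4,4a,5,6,7,8,8a-octahydronaphthalen-1-yl]pentanoate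
Product: 20 (2R)-3-(acetyloxy)-2-hydroxypropyl (3R)-3-methyl-5-[(4aR,8aR)-2,5,5,8a-tetramethyl-3,4,4a,5,6,7,8,8a-octahydronaphthalen-1-yl]pentanoate (CNP0137802.3)
Conditions: vinyl acetate, Novozym 435 (immobilised Candida antarctica lipase B), MTBE, rt
Reagents that add atoms: vinyl acetate, CC(=O)OC=C
Why: The lipase transfers acetyl from vinyl acetate to the primary hydroxyl only and should not accept the bulky β-branched diterpenoyl ester (lipase-catalysed regioselective transesterification under neutral conditions), so the secondary hydroxyl stays free and the glycerol stereocentre is untouched.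

## Compound list

1 | (3R)-5-methoxy-3-methyl-5-oxopentanoic acid | COC(=O)C[C@H](C)CC(=O)O | starting material
2 | methyl (3R)-5-hydroxy-3-methylpentanoate | COC(=O)C[C@H](C)CCO | intermediate
3 | methyl (3S)-5-iodo-3-methylpentanoate | COC(=O)C[C@H](C)CCI | intermediate
4 | pentane-2,4-dione | CC(=O)CC(C)=O | starting material
5 | methyl (3R)-6-acetyl-3-methyl-7-oxooctanoate | COC(=O)C[C@H](C)CCC(C(C)=O)C(C)=O | intermediate
6 | sodium (2Z,6R)-3-acetyl-8-methoxy-6-methyl-8-oxooct-2-en-2-olate | COC(=O)C[C@H](C)CC/C(C(C)=O)=C(\C)[O-].[Na+] | intermediate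
7 | methyl (3R,6Z)-6-acetyl-3-methyl-7-{[(trifluoromethyl)sulfonyl]oxy}oct-6-enoate | COC(=O)C[C@H](C)CC/C(C(C)=O)=C(\C)OS(=O)(=O)C(F)(F)F | intermediate
8 | hexa-1,5-dien-3-ol (racemic) | C=CCC(O)C=C | starting material
9 | 9-{4-[(9-borabicyclo[3.3.1]nonan-9-yl)oxy]hex-5-en-1-yl}-9-borabicyclo[3.3.1]nonane | C=CC(OB1C2CCCC1CCC2)CCCB1C2CCCC1CCC2 | intermediate
10 | methyl (3R,6Z)-6-acetyl-11-hydroxy-3,7-dimethyltrideca-6,12-dienoate (both C11 epimers) | COC(=O)C[C@H](C)CC/C(C(C)=O)=C(\C)CCCC(O)C=C | intermediate
11 | methyl (3R,6Z)-11-hydroxy-3,7-dimethyl-6-(prop-1-en-2-yl)trideca-6,12-dienoate (both C11 epimers) | COC(=O)C[C@H](C)CC/C(C(C)=C)=C(\C)CCCC(O)C=C | intermediate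
12 | methyl (3R,6Z)-3,7-dimethyl-11-oxo-6-(prop-1-en-2-yl)trideca-6,12-dienoate | COC(=O)C[C@H](C)CC/C(C(C)=C)=C(\C)CCCC(=O)C=C | intermediate
13 | methyl (3R)-5-[(4aR,8aR)-2,8a-dimethyl-5-oxo-3,4,4a,5,6,7,8,8a-octahydronaphthalen-1-yl]-3-methylpentanoate (cis-fused) | COC(=O)C[C@H](C)CCC1=C(C)CC[C@H]2C(=O)CCC[C@@]12C | intermediate
14 | methyl (3R)-5-[(4aS,8aR)-2,8a-dimethyl-5-oxo-3,4,4a,5,6,7,8,8a-octahydronaphthalen-1-yl]-3-methylpentanoate (trans-fused) | COC(=O)C[C@H](C)CCC1=C(C)CC[C@@H]2C(=O)CCC[C@@]12C | intermediate
15 | methyl (3R)-3-methyl-5-[(4aR,8aR)-2,5,5,8a-tetramethyl-3,4,4a,5,6,7,8,8a-octahydronaphthalen-1-yl]pentanoate | COC(=O)C[C@H](C)CCC1=C(C)CC[C@@H]2C(C)(C)CCC[C@@]12C | intermediate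
16 | (3R)-3-methyl-5-[(4aR,8aR)-2,5,5,8a-tetramethyl-3,4,4a,5,6,7,8,8a-octahydronaphthalen-1-yl]pentanoic acid | OC(=O)C[C@H](C)CCC1=C(C)CC[C@@H]2C(C)(C)CCC[C@@]12C | intermediate
17 | [(4S)-2,2-dimethyl-1,3-dioxolan-4-yl]methanol | CC1(C)OC[C@H](CO)O1 | starting material
18 | [(4R)-2,2-dimethyl-1,3-dioxolan-4-yl]methyl (3R)-3-methyl-5-[(4aR,8aR)-2,5,5,8a-tetramethyl-3,4,4a,5,6,7,8,8a-octahydronaphthalen-1-yl]pentanoate | CC1(C)OC[C@H](COC(=O)C[C@H](C)CCC2=C(C)CC[C@@H]3C(C)(C)CCC[C@@]23C)O1 | intermediate
19 | (2R)-2,3-dihydroxypropyl (3R)-3-methyl-5-[(4aR,8aR)-2,5,5,8a-tetramethyl-3,4,4a,5,6,7,8,8a-octahydronaphthalen-1-yl]pentanoate | OC[C@@H](O)COC(=O)C[C@H](C)CCC1=C(C)CC[C@@H]2C(C)(C)CCC[C@@]12C | intermediate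
20 | (2R)-3-(acetyloxy)-2-hydroxypropyl (3R)-3-methyl-5-[(4aR,8aR)-2,5,5,8a-tetramethyl-3,4,4a,5,6,7,8,8a-octahydronaphthalen-1-yl]pentanoate | CC(=O)OC[C@@H](O)COC(=O)C[C@H](C)CCC1=C(C)CC[C@@H]2C(C)(C)CCC[C@@]12C | target

## Step count and risks

Total step count: 14. Longest linear sequence: 14 steps (1 to 20; 4, 8 and 17 are purchased and enter directly).

Steps most likely to fail:

1. Step 8. The bulky chiral Lewis acid may discriminate poorly between the two faces of the hindered tetrasubstituted diene, or catalyst-free background cyclisation may intervene; either would give both configurations at C10. Fallback (sets out from 12, returns at 14): 12 is cyclised with the small achiral Lewis acid MeAlCl2 in CH2Cl2 at −78 °C, which should give 13 together with its ring-system mirror form, the (4aS,8aS)-cis-octalone F1. NaOMe in MeOH converts the pair into 14 and the (4aR,8aS)-trans-octalone F2. Ketalisation of the mixture with (2R,3R)-butane-2,3-diol (TsOH, benzene, water removal) gives the butanediol ketal of 14 F3 and the butanediol ketal of the (4aR,8aS)-octalone F4, in which the new stereocentres sit next to the ring fusion, so the two should separate on silica. Mild acid hydrolysis of F3 (PPTS, acetone/H2O) returns 14.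

2. Step 10. The tertiary cation at C4 may lose a proton or undergo a hydride or methyl shift from C5 or C10 before the second methyl group is transferred. Fallback (sets out from 14, returns at 15): Wittig methylenation of 14 (Ph3PCH3Br, KOt-Bu, toluene) gives the C4-methylidene compound F5. Simmons–Smith cyclopropanation (Et2Zn, CH2I2) of the exocyclic alkene, which is far more accessible than the C8=C9 bond flanked by C10, gives the spirocyclopropane F6. Hydrogenolysis (H2, PtO2, AcOH) opens the cyclopropane at a bond to the unsubstituted ring carbon to give 15.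

3. Step 14. Acetylation of the secondary hydroxyl, or migration of the diterpenoyl group from O-1 to O-2 before or after acylation, would give regioisomeric diesters. Fallback (sets out from 16, returns at 20): (R)-glycidol is acetylated (Ac2O, Et3N, DMAP) to (2S)-oxiran-2-ylmethyl acetate F7. Acid 16 opens F7 at the terminal carbon under catalysis by the trivalent cobalt salen tosylate (salen)Co(OTs), with the catalyst enantiomer matched to F7, i-Pr2NEt, MTBE, rt. This carboxylic acid ring-opening of a terminal epoxide leaves the stereocentre untouched and gives 20 with the secondary hydroxyl already free.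

## Further compounds

F1 | step 8 | methyl (3R)-5-[(4aS,8aS)-2,8a-dimethyl-5-oxo-3,4,4a,5,6,7,8,8a-octahydronaphthalen-1-yl]-3-methylpentanoate (cis-fused) | COC(=O)C[C@H](C)CCC1=C(C)CC[C@@H]2C(=O)CCC[C@]12C
F2 | step 8 | methyl (3R)-5-[(4aR,8aS)-2,8a-dimethyl-5-oxo-3,4,4a,5,6,7,8,8a-octahydronaphthalen-1-yl]-3-methylpentanoate (trans-fused) | COC(=O)C[C@H](C)CCC1=C(C)CC[C@H]2C(=O)CCC[C@]12C
F3 | step 8 | (2R,3R)-butane-2,3-diyl ketal of 14 (spiro-1,3-dioxolane at C4) | COC(=O)C[C@H](C)CCC1=C(C)CC[C@@H]2C3(O[C@H](C)[C@@H](C)O3)CCC[C@@]12C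
F4 | step 8 | (2R,3R)-butane-2,3-diyl ketal of F2 (spiro-1,3-dioxolane at C4) | COC(=O)C[C@H](C)CCC1=C(C)CC[C@H]2C3(O[C@H](C)[C@@H](C)O3)CCC[C@]12C
F5 | step 10 | methyl (3R)-5-[(4aR,8aR)-2,8a-dimethyl-5-methylidene-3,4,4a,5,6,7,8,8a-octahydronaphthalen-1-yl]-3-methylpentanoate | COC(=O)C[C@H](C)CCC1=C(C)CC[C@@H]2C(=C)CCC[C@@]12C
F6 | step 10 | methyl (3R)-5-[(4a'R,8a'R)-4a',6'-dimethyl-3',4',4a',7',8',8a'-hexahydro-2'H-spiro[cyclopropane-1,1'-naphthalen]-5'-yl]-3-methylpentanoate | COC(=O)C[C@H](C)CCC1=C(C)CC[C@@H]2C3(CC3)CCC[C@@]12C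
F7 | step 14 | (2S)-oxiran-2-ylmethyl acetate | CC(=O)OC[C@@H]1CO1
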